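**Retrosynthetic overview**
1. The target comes from NBS/water hydrolysis of a spiro dithio ortho ester; the 6-acetate is put on just before, so the electrolysis runs on the free 6,9,15-triol.
2. Key disconnection: O9–C13 and O15–C16. C13 is the α-carbon of the γ-lactone (C13, C14, C15, O, C16) but must receive the C9 oxygen to close the tetrahydrofuran (O, C9, C11, C12, C13). This polarity mismatch is removed by the radical cation of a C13=C16 ketene dithioacetal (C16 in a 1,3-dithiane), and anodic oxidation closes both rings at once.
3. The ketene dithioacetal comes from an α-alkyl-γ-butyrolactone (aluminium thiolate), made by Giese addition of a C11 radical to α-methylene-γ-butyrolactone. The 9α-hydroxy-11-iodide comes from α-face epoxidation of a 9(11)-methylene, because a carbanion adding to the C9 ketone would give the C9 epimer.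
4. Ring B centres: C8 by hydroxyl-directed hydrogenation, C6 by oxidation and thermodynamic reduction. C5, C10 and the cis ring fusion come from an enantioselective Diels–Alder reaction of 2,6-dimethyl-1,4-benzoquinone (ring B) with 4-methylpenta-1,3-diene (ring A).
5. Ring order: ring A onto ring B (step 1), then the tetrahydrofuran and the lactone ring together (step 11).

Key step: step 11

**Conventions and assumptions**
- Labdane numbering is used: ring A is C1–C5 and C10; ring B is C5–C10; the side chain is C11–C16; methyl groups sit on C4 (two), C8 and C10.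
- α is the face of the decalin that carries the C10 methyl group. The target is 5α-H, 6α-OAc, 8α-CH3, 9α-O (C11 is 9β), 10α-CH3, a cis-fused decalin, (5S,6S,8R,9R,10R,13R).
- Assumption: the sense of induction in step 1 is taken from the usual binding model of quinones to the cationic oxazaborolidine. Should the adduct prove antipodal, the catalyst from (R)-α,α-diphenylprolinol is used.

**Route**

Step 1
Reactants: 1 2,6-dimethyl-1,4-benzoquinone; 2 4-methylpenta-1,3-diene
Product: 3 (4aS,8aR)-2,5,5,8a-tetramethyl-4a,5,8,8a-tetrahydronaphthalene-1,4-dione (cis-fused adduct; 5α-H, 10α-CH3, ketones at C6 and C9, alkenes C2=C3 and C7=C8)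
Conditions: (S)-3,3-diphenyl-1-(2-methylphenyl)tetrahydro-1H,3H-pyrrolo[1,2-c][1,3,2]oxazaborole activated with Tf2NH (20 mol %), 2 (3 equiv), CH2Cl2, −78 to −20 °C
Reagents that add atoms: none
Why: Diels–Alder reaction under a chiral cationic oxazaborolidine, which binds the less hindered carbonyl flanked by two vinylic C–H so that the CH2 terminus of the diene attacks the methyl-bearing carbon and the gem-dimethyl terminus bonds to the CH carbon (also the sterically easier regiochemistry, as no adjacent quaternary carbons arise); suprafacial addition closes ring A with the cis fusion (C5–H and C10–CH3) and the shielded face of the bound quinone sets the absolute configuration (5S,10R).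

Step 2
Reactants: 3 Diels–Alder adduct
Product: 4 (4R,4aS,8aR)-4-hydroxy-2,5,5,8a-tetramethyl-4a,5,8,8a-tetrahydronaphthalen-1(4H)-one (6β-hydroxy-7-en-9-one)
Conditions: NaBH4, CeCl3·7H2O, MeOH, −78 °C
Reagents that add atoms: none
Why: Luche 1,2-reduction should take the less hindered enone carbonyl C6 (between the C5 methine and a vinylic CH) in preference to C9 (between quaternary C10 and the methylated C8), and hydride should enter from the convex α face of the cis-fused bicycle, so that the new hydroxyl is 6β (6R), wanted here only as a directing group.

Step 3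
Reactants: 4 6β-hydroxy enone
Product: 5 (2R,4R,4aS,8aR)-4-hydroxy-2,5,5,8a-tetramethyloctahydronaphthalen-1(2H)-one (6β-hydroxy-8α-methyl 9-ketone, ring A saturated)
Conditions: H2 (1 atm), [Ir(cod)(PCy3)(py)]PF6 (5 mol %), CH2Cl2, rt
Reagents that add atoms: none
Why: Hydroxyl-directed homogeneous hydrogenation in which the 6β-hydroxyl binds the cationic iridium and delivers hydrogen to the β face of C7=C8, which places the C8 methyl on the α face (8R) against the steric bias of the bicycle; the cis-disubstituted C2=C3 bond is saturated in the same operation.

Step 4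
Reactants: 5 6β-hydroxy-8α-methyl 9-ketone
Product: 6 4,4,8α,10α-tetramethyl-9-methylidene-5α-H-decalin-6β-ol
Conditions: Cp2Ti(μ-CH2)(μ-Cl)AlMe2 (3 equiv), pyridine (cat.), THF–toluene, −40 °C to rt; aq. NaOH work-up
Reagents that add atoms: Tebbe reagent, written as Cp2Ti=CH2 with ClAlMe2, C=[Ti](C1C=CC=C1)C1C=CC=C1.C[Al](C)Cl
Why: Tebbe methylenation, whose small and non-basic titanium methylidene should olefinate the hindered, enolisable C9 ketone without epimerising C8 (the free hydroxyl only consumes reagent), and which sets the C9 carbon apart from C6 for the redox correction that follows.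

Step 5
Reactants: 6 6β-alcohol
Product: 7 4,4,8α,10α-tetramethyl-9-methylidene-5α-H-decalin-6-one
Conditions: Dess–Martin periodinane, pyridine, CH2Cl2, 0 °C to rt; used crude
Reagents that add atoms: none
Why: Dess–Martin oxidation under buffered, non-epimerising conditions removes the C6 centre that served as directing group and leaves the exocyclic alkene, C8 and the cis ring fusion untouched.

Step 6
Reactants: 7 6-ketone
Product: 8 4,4,8α,10α-tetramethyl-9-methylidene-5α-H-decalin-6α-ol
Conditions: Li, NH3(l)–THF, t-BuOH (2.2 equiv), −78 °C; then NH4Cl
Reagents that add atoms: none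
Why: Dissolving-metal reduction should give the thermodynamically preferred alcohol: with the C8 and C10 methyl groups both α, ring B is held in the chair that keeps them equatorial, and there the equatorial hydroxyl is 6α (6S) while the 6β epimer would be syn-axial to C1; the isolated 1,1-disubstituted alkene is not reduced.

Step 7
Reactants: 8 6α-alcohol
Product: 9 9α,11-epoxy-4,4,8α,10α-tetramethyl-5α-H-decalin-6α-ol (spiro oxirane at C9, oxygen α, C11 β)
Conditions: mCPBA, CH2Cl2, 0 °C; aq. NaHCO3 wash
Reagents that add atoms: mCPBA (3-chloroperoxybenzoic acid), OOC(=O)c1cccc(Cl)c1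
Why: Prilezhaev epoxidation, in which the β face of the 9(11)-methylene is screened by the axial C1 methylene of ring A so that the peracid should add to the α face and set the oxygen 9α (9R); a carbanion adding to the C9 ketone would enter from that same α face and give the C9 epimer, which is why the C9–O bond is made by oxidation.

Step 8
Reactants: 9 9α,11-epoxide
Product: 10 9β-(iodomethyl)-4,4,8α,10α-tetramethyl-5α-H-decalin-6α,9α-diol
Conditions: LiI, AcOH, THF, 0 °C to rt
Reagents that add atoms: lithium iodide, [Li+].[I-]
Why: SN2 opening of the 1,1-disubstituted epoxide by iodide at the primary carbon C11 leaves the C9–O bond, and with it the C9 configuration, untouched.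

Step 9
Reactants: 10 iodohydrin; 11 α-methylene-γ-butyrolactone
Product: 12 3-[2-(6α,9α-dihydroxy-4,4,8α,10α-tetramethyl-5α-H-decalin-9β-yl)ethyl]dihydrofuran-2(3H)-one (C13 epimers)
Conditions: 11 (5 equiv), Bu3SnH (slow addition), AIBN (cat.), toluene, 80 °C
Reagents that add atoms: none
Why: Giese reaction in which the primary C11 radical adds to the methylene carbon (C12) of the acceptor and the α-carbonyl radical is reduced by Bu3SnH; free hydroxyls are tolerated and the new C13 centre becomes sp2 in the next step, so its configuration is of no concern.

Step 10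
Reactants: 12 hydroxy lactone
Product: 13 2-[1-hydroxy-5-(6α,9α-dihydroxy-4,4,8α,10α-tetramethyl-5α-H-decalin-9β-yl)pentan-3-ylidene]-1,3-dithiane (6,9,15-triol with the C13=C16 ketene dithioacetal)
Conditions: AlMe3 (7 equiv), propane-1,3-dithiol (3 equiv), CH2Cl2, 0 °C to reflux; aq. NaOH work-up, Et3N-deactivated silica
Reagents that add atoms: propane-1,3-dithiol, SCCCS
Why: Aluminium thiolate conversion of a lactone into a ketene dithioacetal: bis(dimethylaluminium) propane-1,3-dithiolate puts both sulfur atoms on the lactone carbonyl carbon C16, loss of the C13 hydrogen gives the tetrasubstituted C13=C16 bond, and the ring oxygen is released as the C15 hydroxyl, so the substrate of the key step arises without protecting groups.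

Step 11
Reactants: 13 triol ketene dithioacetal
Product: 14 (13R)-6α-hydroxy-9α,13-epoxy spiro compound with C16 as cyclic dithio ortho ester (C16 bonded to O15 and to both sulfur atoms of the 1,3-dithiane)
Conditions: reticulated vitreous carbon anode, Pt cathode, undivided cell, LiClO4 (0.1 M), MeOH–THF (3:7), 2,6-lutidine (6 equiv), constant current (8 mA), 2.2 F/mol, rt
Reagents that add atoms: none
Why: The ketene dithioacetal is oxidised at the carbon anode far more easily than the alcohols and gives a radical cation whose carbon remote from sulfur, C13, is attacked by the tertiary C9 hydroxyl; a second electron is lost from the sulfur-stabilised C16 radical and the resulting dithiocarbenium ion is captured by the C15 hydroxyl, with 2,6-lutidine taking up the protons. The closest known reaction type is the anodic coupling of ketene dithioacetal radical cations with tethered alcohols, which gives tetrahydrofurans with a fully substituted carbon next to oxygen. The ether ring (O, C9, C11, C12, C13) closes 5-exo-trig onto the C13=C16 bond, and the lactone-level ring (C13, C14, C15, O, C16) closes 5-exo-trig onto the C16=S+ bond. C13 (13R) is the only new stereocentre and is under substrate control: in the closing transition state the bulky dithiane carbon C16 should turn to the side of the tertiary C8, and the slimmer C14 chain to the side of the quaternary C10 with its axial C1 methylene. The step needs the C9 hydroxyl to win at C13 over the C15 and C6 hydroxyls and over methanol, and needs attack at C13 rather than C16: the C15 hydroxyl would have to form an oxetane and the C6 hydroxyl an eight-membered ring, the intramolecular attack from the fully substituted C9 outruns the solvent, and only attack at C13 leaves the sulfur-stabilised radical. A hindered tertiary alcohol of this kind is a poor nucleophile in polar substitution but adds readily to a radical cation, which is why the umpolung is done this way.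

Step 12
Reactants: 14 6α-hydroxy dithio ortho ester
Product: 15 6α-acetoxy-9α,13-epoxy spiro dithio ortho ester (6-O-acetate of 14)
Conditions: Ac2O, DMAP, pyridine, CH2Cl2, rt
Reagents that add atoms: acetic anhydride, CC(=O)OC(C)=O
Why: DMAP-catalysed acetylation of the only remaining hydroxyl (equatorial 6α-OH) under basic conditions that the dithio ortho ester tolerates.

Step 13
Reactants: 15 acetoxy dithio ortho ester
Product: 16 target, (5S,6S,8R,9R,10R,13R)-6-acetoxy-9,13-epoxy-16,15-olide of the cis-fused labdane skeleton
Conditions: NBS, NaHCO3, acetone–H2O (9:1), 0 °C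
Reagents that add atoms: water, O
Why: Oxidative hydrolysis of the cyclic dithio ortho ester (bromosulfonium formation by NBS, C–S cleavage, attack of water) should unveil the C16 lactone carbonyl without touching the acetate or the fully substituted C9 and C13.

**Compound list**
1 | 2,6-dimethyl-1,4-benzoquinone | CC1=CC(=O)C=C(C)C1=O | starting material
2 | 4-methylpenta-1,3-diene | CC(C)=CC=C | starting material
3 | (4aS,8aR)-2,5,5,8a-tetramethyl-4a,5,8,8a-tetrahydronaphthalene-1,4-dione | O=C1C=C(C)C(=O)[C@]2(C)CC=CC(C)(C)[C@H]12 | intermediate
4 | (4R,4aS,8aR)-4-hydroxy-2,5,5,8a-tetramethyl-4a,5,8,8a-tetrahydronaphthalen-1(4H)-one | O[C@@H]1C=C(C)C(=O)[C@]2(C)CC=CC(C)(C)[C@H]12 | intermediate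
5 | (2R,4R,4aS,8aR)-4-hydroxy-2,5,5,8a-tetramethyloctahydronaphthalen-1(2H)-one | O[C@@H]1C[C@@H](C)C(=O)[C@]2(C)CCCC(C)(C)[C@H]12 | intermediate
6 | 4,4,8α,10α-tetramethyl-9-methylidene-5α-H-decalin-6β-ol | O[C@@H]1C[C@@H](C)C(=C)[C@]2(C)CCCC(C)(C)[C@H]12 | intermediate
7 | 4,4,8α,10α-tetramethyl-9-methylidene-5α-H-decalin-6-one | O=C1C[C@@H](C)C(=C)[C@]2(C)CCCC(C)(C)[C@H]12 | intermediate
8 | 4,4,8α,10α-tetramethyl-9-methylidene-5α-H-decalin-6α-ol | O[C@H]1C[C@@H](C)C(=C)[C@]2(C)CCCC(C)(C)[C@H]12 | intermediate
9 | 9α,11-epoxy-4,4,8α,10α-tetramethyl-5α-H-decalin-6α-ol | O[C@H]1C[C@@H](C)[C@]2(CO2)[C@]3(C)CCCC(C)(C)[C@H]13 | intermediate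
10 | 9β-(iodomethyl)-4,4,8α,10α-tetramethyl-5α-H-decalin-6α,9α-diol | O[C@H]1C[C@@H](C)[C@](O)(CI)[C@]2(C)CCCC(C)(C)[C@H]12 | intermediate
11 | α-methylene-γ-butyrolactone (3-methylidenedihydrofuran-2(3H)-one) | C=C1CCOC1=O | starting material
12 | 3-[2-(6α,9α-dihydroxy-4,4,8α,10α-tetramethyl-5α-H-decalin-9β-yl)ethyl]dihydrofuran-2(3H)-one (C13 epimers) | O[C@H]1C[C@@H](C)[C@](O)(CCC3CCOC3=O)[C@]2(C)CCCC(C)(C)[C@H]12 | intermediate
13 | 2-[1-hydroxy-5-(6α,9α-dihydroxy-4,4,8α,10α-tetramethyl-5α-H-decalin-9β-yl)pentan-3-ylidene]-1,3-dithiane | O[C@H]1C[C@@H](C)[C@](O)(CCC(CCO)=C3SCCCS3)[C@]2(C)CCCC(C)(C)[C@H]12 | intermediate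
14 | (13R)-6α-hydroxy-9α,13-epoxy spiro ether with C16 as cyclic dithio ortho ester | O[C@H]1C[C@@H](C)[C@]2(CC[C@]3(CCOC34SCCCS4)O2)[C@]2(C)CCCC(C)(C)[C@H]12 | intermediate
15 | (13R)-6α-acetoxy-9α,13-epoxy spiro ether with C16 as cyclic dithio ortho ester | CC(=O)O[C@H]1C[C@@H](C)[C@]2(CC[C@]3(CCOC34SCCCS4)O2)[C@]2(C)CCCC(C)(C)[C@H]12 | intermediate
16 | (5S,6S,8R,9R,10R,13R)-6-acetoxy-9,13-epoxy-16,15-olide (CNP0081177.1) | CC(=O)O[C@H]1C[C@@H](C)[C@]2(CC[C@]3(CCOC3=O)O2)[C@]2(C)CCCC(C)(C)[C@H]12 | target

**Step count**
Total: 13 steps. Longest linear sequence: 13 steps (from 1 and 2 to 16).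

**Steps most likely to fail**

Step 11 (key step). The hindered C9 hydroxyl may add too slowly to the radical cation, so that methanol addition or over-oxidation of the dithiane takes over, or the closure may show poor facial selectivity at C13. The fallback is a polar closure that sets out from lactone 12. The lithium enolate (excess LDA, THF, −78 °C) is brominated at C13 with CBr4 to give the 13-bromo lactone F1. Silver triflate with 2,6-di-tert-butylpyridine in CH2Cl2 then ionises the tertiary bromide and the C9 hydroxyl closes the tetrahydrofuran (silver-assisted intramolecular Williamson-type etherification) to the 6α-hydroxy spiro ether lactone F2, with C13 epimers separated at this stage. Acetylation as in step 12 (Ac2O, DMAP, pyridine) gives the target 16, where the route is rejoined.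

Step 1. The Z-substituted diene has a low share of the s-cis conformer, so cycloaddition may be slow, the strong Lewis acid may oligomerise it, or enantiofacial discrimination may be poor. The fallback moves enantiocontrol from the catalyst to a resolution. From 1 and 2 the racemic adduct 3 is made under BF3·OEt2 (or thermally under high pressure) and reduced as in step 2 to racemic 4. Steglich esterification (DCC, DMAP) with (S)-O-methylmandelic acid gives two diastereomeric esters. The ester of the (4R,4aS,8aR) alcohol, the (S)-O-methylmandelate F3, is separated by crystallisation or chromatography and its configuration secured by X-ray analysis. LiOH in aqueous THF returns enantiopure 4, where the route is rejoined.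

Step 7. The peracid may attack the β face of the exocyclic alkene, which would give the 9β,11-epoxide and hence the C9 epimer. The fallback replaces the syn epoxidation by an anti addition from alkene 8. NBS in acetone with a large excess of water would place the bromonium ion on that same β face, and water opens it at the tertiary C9 from the α face (Markovnikov, anti). This gives the 11-bromo-6α,9α-diol F4 with the required C9 configuration. F4 enters the Giese reaction of step 9 in place of 10, and the route is rejoined at lactone 12.

**Further compounds**
F1 | step 11 | 3-bromo-3-[2-(6α,9α-dihydroxy-4,4,8α,10α-tetramethyl-5α-H-decalin-9β-yl)ethyl]dihydrofuran-2(3H)-one (C13 epimers) | O[C@H]1C[C@@H](C)[C@](O)(CCC3(Br)CCOC3=O)[C@]2(C)CCCC(C)(C)[C@H]12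
F2 | step 11 | (5S,6S,8R,9R,10R,13R)-6-hydroxy-9,13-epoxy-16,15-olide (desacetyl target) | O[C@H]1C[C@@H](C)[C@]2(CC[C@]3(CCOC3=O)O2)[C@]2(C)CCCC(C)(C)[C@H]12
F3 | step 1 | (S)-O-methylmandelate of alcohol 4 | CO[C@H](C(=O)O[C@@H]1C=C(C)C(=O)[C@]2(C)CC=CC(C)(C)[C@H]12)c1ccccc1
F4 | step 7 | 9β-(bromomethyl)-4,4,8α,10α-tetramethyl-5α-H-decalin-6α,9α-diol | O[C@H]1C[C@@H](C)[C@](O)(CBr)[C@]2(C)CCCC(C)(C)[C@H]12
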